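**Strategy**

Everything hinges on cutting ring C at the aryl ether bond O1–C8a. The structural feature used is that O1 bridges the stereogenic benzylic carbon C2 and the aromatic carbon C8a of ring A: the heterocycle can therefore be closed by a copper-catalysed intramolecular O-arylation that leaves every bond at C2 and C3 as it is. In one operation an open-chain threo diol monoether becomes the cis-2,3-chroman with both stereocentres already in place. The precursor is a (1R,2R)-1,3-diarylpropane-1,2-diol with a free benzylic hydroxyl, an allyl ether on the neighbouring oxygen (the later O3), a bromine on ring A ortho to the side chain, and benzyl ethers on all four phenols.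

Key step: step 10

Remark on the design: O3 is capped as an allyl ether, not a p-methoxybenzyl ether, because benzylated flavans lose hydride from C4 to quinone oxidants such as DDQ; the allyl ether still chelates magnesium, is inert to the copper coupling and leaves by isomerisation and acid methanolysis.

Assumption: 2-(allyloxy)acetic acid (7) is taken as a catalogue compound; otherwise it is one step from bromoacetic acid and allyl alcohol (NaH, THF).

**Route**

Step 1
Reactants: 1 5-bromoresorcinol
Product: 2 1,3-bis(benzyloxy)-5-bromobenzene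
Conditions: BnBr, K2CO3, DMF, 60 °C
Reagents that add atoms: benzyl bromide BrCc1ccccc1
Why: Williamson etherification of both phenols, with no competing nucleophilic site.

Step 2
Reactants: 2 1,3-bis(benzyloxy)-5-bromobenzene
Product: 4 2,4-bis(benzyloxy)-6-bromobenzaldehyde, via aryl iminium chloride 3 (not isolated)
Conditions: POCl3, DMF, 0 → 70 °C; then aq. NaOAc
Reagents that add atoms: N,N-dimethylformamide CN(C)C=O; water O
Why: Vilsmeier–Haack formylation, in which the chloroiminium ion should attack the ring carbon para to one benzyloxy group and ortho to the other (next to bromine) in preference to the carbon flanked by both ethers, as in the dimethyl ether series, and hydrolysis of the iminium salt gives the aldehyde.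

Step 3
Reactants: 4 2,4-bis(benzyloxy)-6-bromobenzaldehyde
Product: 5 [2,4-bis(benzyloxy)-6-bromophenyl]methanol
Conditions: NaBH4, THF/MeOH, 0 °C
Reagents that add atoms: none
Why: Borohydride reduction of an aryl aldehyde, which leaves the aryl bromide and the benzyl ethers untouched.

Step 4
Reactants: 5 [2,4-bis(benzyloxy)-6-bromophenyl]methanol
Product: 6 1,5-bis(benzyloxy)-3-bromo-2-(bromomethyl)benzene
Conditions: PBr3, Et2O/CH2Cl2, 0 °C; used crude
Reagents that add atoms: phosphorus tribromide BrP(Br)Br
Why: Conversion of an activated benzylic alcohol into the bromide through its phosphite ester at low temperature, the product being carried on at once because electron-rich benzylic bromides ionise easily.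

Step 5
Reactants: 7 2-(allyloxy)acetic acid; 8 (S)-4-benzyloxazolidin-2-one
Product: 10 (S)-3-[2-(allyloxy)acetyl]-4-benzyloxazolidin-2-one, via mixed pivalic anhydride 9 (not isolated)
Conditions: PivCl, Et3N, THF, −20 °C; then 8, LiCl, −20 °C → rt
Reagents that add atoms: none
Why: N-acylation of the oxazolidinone by a mixed pivalic anhydride under LiCl/Et3N activation, the hindered pivaloyl carbonyl directing attack to the glycolyl carbonyl.

Step 6
Reactants: 10 (S)-3-[2-(allyloxy)acetyl]-4-benzyloxazolidin-2-one (1.5 equiv); 6 1,5-bis(benzyloxy)-3-bromo-2-(bromomethyl)benzene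
Product: 11 (S)-4-benzyl-3-{(2R)-2-(allyloxy)-3-[2,4-bis(benzyloxy)-6-bromophenyl]propanoyl}oxazolidin-2-one
Conditions: NaHMDS, THF, −78 °C; then 6, −78 → −45 °C
Reagents that add atoms: none
Why: Evans glycolate alkylation, in which the chelated Z-sodium enolate is shielded on one face by the C4 benzyl group of the auxiliary so that the benzylic bromide enters from the opposite face and sets the (R) centre that becomes C3.

Step 7
Reactants: 11 alkylated imide
Product: 12 (2R)-2-(allyloxy)-3-[2,4-bis(benzyloxy)-6-bromophenyl]propan-1-ol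
Conditions: LiBH4, MeOH (1 equiv), Et2O, 0 °C
Reagents that add atoms: none
Why: Reductive cleavage of the N-acyl oxazolidinone at the exocyclic carbonyl, which releases the auxiliary and does not touch the α-alkoxy stereocentre, the alkene or the aryl bromide.

Step 8
Reactants: 12 (2R)-2-(allyloxy)-3-[2,4-bis(benzyloxy)-6-bromophenyl]propan-1-ol
Product: 13 (2R)-2-(allyloxy)-3-[2,4-bis(benzyloxy)-6-bromophenyl]propanal
Conditions: Dess–Martin periodinane, NaHCO3, CH2Cl2, 0 °C → rt; used crude
Reagents that add atoms: none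
Why: Dess–Martin oxidation under buffered, non-basic conditions, so the epimerisable α-alkoxy aldehyde should be obtained without loss of configuration if used directly.

Step 9
Reactants: 13 (2R)-2-(allyloxy)-3-[2,4-bis(benzyloxy)-6-bromophenyl]propanal; 14 4-bromo-1,2-bis(benzyloxy)benzene
Product: 16 (1R,2R)-2-(allyloxy)-1-[3,4-bis(benzyloxy)phenyl]-3-[2,4-bis(benzyloxy)-6-bromophenyl]propan-1-ol, via aryl Grignard reagent 15 (not isolated)
Conditions: 14, Mg, THF, 40 °C; then 13, MgBr2·OEt2, CH2Cl2, −78 °C
Reagents that add atoms: none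
Why: Cram-chelate-controlled Grignard addition, in which magnesium bridges the aldehyde oxygen and the α-allyloxy oxygen and the aryl group adds to the carbonyl face away from the arylmethyl substituent, which should give the 1,2-syn (threo) alcohol with the new carbinol centre (R), while the aryl bromide of 13 does not exchange with an aryl Grignard at −78 °C.

Step 10
Reactants: 16 (1R,2R)-2-(allyloxy)-1-[3,4-bis(benzyloxy)phenyl]-3-[2,4-bis(benzyloxy)-6-bromophenyl]propan-1-ol
Product: 17 (2R,3R)-3-(allyloxy)-5,7-bis(benzyloxy)-2-[3,4-bis(benzyloxy)phenyl]chromane (3-O-allyl-5,7,3',4'-tetra-O-benzylepicatechin)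
Conditions: CuI (10 mol %), 3,4,7,8-tetramethyl-1,10-phenanthroline (20 mol %), Cs2CO3, toluene (0.02 M), 110 °C
Reagents that add atoms: none
Why: Cs2CO3 converts the single free hydroxyl into a copper(I) alkoxide held by the phenanthroline ligand; this inserts into the C–Br bond of ring A to give a seven-membered Cu(III) metallacycle (Cu, C8a, C4a, C4, C3, C2, O1), and C–O reductive elimination releases the chroman and Cu(I). The closest known reaction type is the intramolecular Ullmann-type (copper-catalysed) etherification of secondary alcohols with aryl bromides that gives chromans and flavans. Ring C is closed as a six-membered ring by ipso substitution at C8a (formally 6-exo), the oxygen staying attached to C2 throughout. No stereocentre is created: the C2–O, C2–H and C2–aryl bonds and all bonds at C3 are spectators, so the (1R,2R)-threo array becomes the (2R,3R)-cis-2,3 chroman. The step needs chemoselectivity for six-ring closure through the benzylic oxygen over five-ring closure through O3 and over intermolecular coupling; the allyl cap on O3 leaves one nucleophilic oxygen and dilution suppresses oligomers. Copper is preferred to palladium because it neither oxidises the benzylic alkoxide by β-hydride elimination nor engages the allyl ether.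

Step 11
Reactants: 17 3-O-allyl-5,7,3',4'-tetra-O-benzylepicatechin
Product: 19 (2R,3R)-5,7-bis(benzyloxy)-2-[3,4-bis(benzyloxy)phenyl]chroman-3-ol (5,7,3',4'-tetra-O-benzyl-(−)-epicatechin), via propenyl ether 18 (not isolated)
Conditions: [Ir(cod)(PMePh2)2]PF6 (cat., H2-activated), THF, rt; then TsOH·H2O (cat.), MeOH/CH2Cl2, rt
Reagents that add atoms: none
Why: Iridium-hydride-catalysed isomerisation of the allyl ether to the (E)-prop-1-enyl ether followed by acid-catalysed methanolysis of the enol ether, a non-oxidative sequence that spares C4–H, the benzyl ethers and the configuration at C2 and C3.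

Step 12
Reactants: 20 3,5-dihydroxy-4-methoxybenzoic acid
Product: 22 3,5-bis(benzyloxy)-4-methoxybenzoic acid, via benzyl ester 21 (not isolated)
Conditions: BnBr, K2CO3, DMF, 60 °C; then NaOH, MeOH/H2O, 65 °C; HCl
Reagents that add atoms: benzyl bromide BrCc1ccccc1
Why: Exhaustive Williamson benzylation of both phenols and the carboxylate followed by saponification of the benzyl ester, under which aryl benzyl ethers are stable.

Step 13
Reactants: 19 5,7,3',4'-tetra-O-benzyl-(−)-epicatechin; 22 3,5-bis(benzyloxy)-4-methoxybenzoic acid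
Product: 23 (2R,3R)-5,7-bis(benzyloxy)-2-[3,4-bis(benzyloxy)phenyl]chroman-3-yl 3,5-bis(benzyloxy)-4-methoxybenzoate
Conditions: DCC, DMAP, CH2Cl2, rt
Reagents that add atoms: none
Why: Steglich esterification, in which the acylpyridinium formed from the O-acylisourea should acylate the hindered axial C3 hydroxyl with retention because no bond at C3 is broken.

Step 14
Reactants: 23 hexabenzyl ester
Product: 24 epicatechin 3-O-(4-O-methylgallate)
Conditions: H2 (1 atm), Pd(OH)2/C, THF/MeOH, rt
Reagents that add atoms: none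
Why: Hydrogenolysis of the six aryl benzyl ethers under neutral conditions, which should leave the ester, the methyl ether and both stereocentres untouched.

**Compound list**

1 | 5-bromoresorcinol | Oc1cc(O)cc(Br)c1 | starting material
2 | 1,3-bis(benzyloxy)-5-bromobenzene | Brc1cc(OCc2ccccc2)cc(OCc2ccccc2)c1 | intermediate
3 | N-[2,4-bis(benzyloxy)-6-bromobenzylidene]-N-methylmethanaminium chloride | C[N+](C)=Cc1c(Br)cc(OCc2ccccc2)cc1OCc1ccccc1.[Cl-] | intermediate
4 | 2,4-bis(benzyloxy)-6-bromobenzaldehyde | O=Cc1c(Br)cc(OCc2ccccc2)cc1OCc1ccccc1 | intermediate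
5 | [2,4-bis(benzyloxy)-6-bromophenyl]methanol | OCc1c(Br)cc(OCc2ccccc2)cc1OCc1ccccc1 | intermediate
6 | 1,5-bis(benzyloxy)-3-bromo-2-(bromomethyl)benzene | BrCc1c(Br)cc(OCc2ccccc2)cc1OCc1ccccc1 | intermediate
7 | 2-(allyloxy)acetic acid | C=CCOCC(=O)O | starting material
8 | (S)-4-benzyloxazolidin-2-one | O=C1N[C@@H](Cc2ccccc2)CO1 | starting material
9 | 2-(allyloxy)acetic pivalic anhydride | C=CCOCC(=O)OC(=O)C(C)(C)C | intermediate
10 | (S)-3-[2-(allyloxy)acetyl]-4-benzyloxazolidin-2-one | C=CCOCC(=O)N1C(=O)OC[C@@H]1Cc1ccccc1 | intermediate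
11 | (S)-4-benzyl-3-{(2R)-2-(allyloxy)-3-[2,4-bis(benzyloxy)-6-bromophenyl]propanoyl}oxazolidin-2-one | C=CCO[C@H](Cc1c(Br)cc(OCc2ccccc2)cc1OCc1ccccc1)C(=O)N1C(=O)OC[C@@H]1Cc1ccccc1 | intermediate
12 | (2R)-2-(allyloxy)-3-[2,4-bis(benzyloxy)-6-bromophenyl]propan-1-ol | C=CCO[C@H](Cc1c(Br)cc(OCc2ccccc2)cc1OCc1ccccc1)CO | intermediate
13 | (2R)-2-(allyloxy)-3-[2,4-bis(benzyloxy)-6-bromophenyl]propanal | C=CCO[C@H](Cc1c(Br)cc(OCc2ccccc2)cc1OCc1ccccc1)C=O | intermediate
14 | 4-bromo-1,2-bis(benzyloxy)benzene | Brc1ccc(OCc2ccccc2)c(OCc2ccccc2)c1 | starting material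
15 | [3,4-bis(benzyloxy)phenyl]magnesium bromide | Br[Mg]c1ccc(OCc2ccccc2)c(OCc2ccccc2)c1 | intermediate
16 | (1R,2R)-2-(allyloxy)-1-[3,4-bis(benzyloxy)phenyl]-3-[2,4-bis(benzyloxy)-6-bromophenyl]propan-1-ol | C=CCO[C@H](Cc1c(Br)cc(OCc2ccccc2)cc1OCc1ccccc1)[C@H](O)c1ccc(OCc2ccccc2)c(OCc2ccccc2)c1 | intermediate
17 | (2R,3R)-3-(allyloxy)-5,7-bis(benzyloxy)-2-[3,4-bis(benzyloxy)phenyl]chromane | C=CCO[C@@H]1Cc2c(OCc3ccccc3)cc(OCc3ccccc3)cc2O[C@@H]1c1ccc(OCc2ccccc2)c(OCc2ccccc2)c1 | intermediate
18 | (2R,3R)-5,7-bis(benzyloxy)-2-[3,4-bis(benzyloxy)phenyl]-3-[(E)-prop-1-enyloxy]chromane | C/C=C/O[C@@H]1Cc2c(OCc3ccccc3)cc(OCc3ccccc3)cc2O[C@@H]1c1ccc(OCc2ccccc2)c(OCc2ccccc2)c1 | intermediate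
19 | (2R,3R)-5,7-bis(benzyloxy)-2-[3,4-bis(benzyloxy)phenyl]chroman-3-ol | O[C@@H]1Cc2c(OCc3ccccc3)cc(OCc3ccccc3)cc2O[C@@H]1c1ccc(OCc2ccccc2)c(OCc2ccccc2)c1 | intermediate
20 | 3,5-dihydroxy-4-methoxybenzoic acid | COc1c(O)cc(C(=O)O)cc1O | starting material
21 | benzyl 3,5-bis(benzyloxy)-4-methoxybenzoate | COc1c(OCc2ccccc2)cc(C(=O)OCc2ccccc2)cc1OCc1ccccc1 | intermediate
22 | 3,5-bis(benzyloxy)-4-methoxybenzoic acid | COc1c(OCc2ccccc2)cc(C(=O)O)cc1OCc1ccccc1 | intermediate
23 | (2R,3R)-5,7-bis(benzyloxy)-2-[3,4-bis(benzyloxy)phenyl]chroman-3-yl 3,5-bis(benzyloxy)-4-methoxybenzoate | COc1c(OCc2ccccc2)cc(C(=O)O[C@@H]2Cc3c(OCc4ccccc4)cc(OCc4ccccc4)cc3O[C@@H]2c2ccc(OCc3ccccc3)c(OCc3ccccc3)c2)cc1OCc1ccccc1 | intermediate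
24 | epicatechin 3-O-(4-O-methylgallate), (2R,3R) | COc1c(O)cc(C(=O)O[C@@H]2Cc3c(O)cc(O)cc3O[C@@H]2c2ccc(O)c(O)c2)cc1O | target

**Step count**

Total: 14 steps. Longest linear sequence: 12 steps (1, 2, 3, 4, 6, 7, 8, 9, 10, 11, 13, 14).

**Steps most likely to fail**

Step 10. The copper alkoxide may fail to insert into the ortho-substituted C–Br bond, so that protodebromination or intermolecular etherification outruns ring closure. The fallback reverses the polarity at C8a and keeps the same O1–C8a bond. It sets out from 16: Miyaura borylation (B2pin2, Pd(dppf)Cl2, KOAc, dioxane, 90 °C) should give the aryl pinacol boronate F1. KHF2 in MeOH/H2O converts it into the potassium aryltrifluoroborate F2. Intramolecular Chan–Lam oxidative etherification (Cu(OAc)2·H2O, DMAP, 4 Å sieves, O2, CH2Cl2, rt) should then close ring C, again with the C2–O bond untouched. The fallback comes back to the route at 17.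

Step 9. THF from the Grignard solution may compete for magnesium, so that the open Felkin pathway erodes the facial selectivity and the C1 epimer forms alongside 16. The fallback moves stereocontrol from aryl addition to hydride addition. It sets out from 16 as its mixture of C1 epimers: Dess–Martin oxidation gives the (R)-2-(allyloxy) aryl ketone F3. Reduction with the bulky, non-chelating K-Selectride (THF, −78 °C) should follow the polar Felkin–Anh model, which for the ketone delivers the threo alcohol. The fallback comes back at 16.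

Step 6. The electron-rich benzylic bromide may ionise and self-condense, or the glycolate enolate may decompose, before C-alkylation occurs. The fallback forms the same C–C bond by an aldol reaction from the stable aldehyde 4, which also bypasses steps 3 and 4. Acid 7 is coupled with (R)-4-benzyloxazolidin-2-one as in step 5 to give the enantiomeric glycolyl imide F4. Its boron enolate (Bu2BOTf, Et3N, CH2Cl2, −78 → 0 °C) adds to 4 in an Evans syn aldol reaction to give the (2R,3S)-β-hydroxy imide F5. Ionic deoxygenation of the doubly alkoxy-activated benzylic alcohol (Et3SiH, TFA, CH2Cl2, 0 °C) gives the (2R)-imide F6. LiBH4 reduction as in step 7 brings the fallback back to the route at 12.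

**Further compounds**

F1 | step 10 | (1R,2R)-2-(allyloxy)-1-[3,4-bis(benzyloxy)phenyl]-3-[2,4-bis(benzyloxy)-6-(4,4,5,5-tetramethyl-1,3,2-dioxaborolan-2-yl)phenyl]propan-1-ol | C=CCO[C@H](Cc1c(B2OC(C)(C)C(C)(C)O2)cc(OCc2ccccc2)cc1OCc1ccccc1)[C@H](O)c1ccc(OCc2ccccc2)c(OCc2ccccc2)c1
F2 | step 10 | potassium {2-[(2R,3R)-2-(allyloxy)-3-[3,4-bis(benzyloxy)phenyl]-3-hydroxypropyl]-3,5-bis(benzyloxy)phenyl}trifluoroborate | C=CCO[C@H](Cc1c([B-](F)(F)F)cc(OCc2ccccc2)cc1OCc1ccccc1)[C@H](O)c1ccc(OCc2ccccc2)c(OCc2ccccc2)c1.[K+]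
F3 | step 9 | (2R)-2-(allyloxy)-1-[3,4-bis(benzyloxy)phenyl]-3-[2,4-bis(benzyloxy)-6-bromophenyl]propan-1-one | C=CCO[C@H](Cc1c(Br)cc(OCc2ccccc2)cc1OCc1ccccc1)C(=O)c1ccc(OCc2ccccc2)c(OCc2ccccc2)c1
F4 | step 6 | (R)-3-[2-(allyloxy)acetyl]-4-benzyloxazolidin-2-one | C=CCOCC(=O)N1C(=O)OC[C@H]1Cc1ccccc1
F5 | step 6 | (R)-4-benzyl-3-{(2R,3S)-2-(allyloxy)-3-[2,4-bis(benzyloxy)-6-bromophenyl]-3-hydroxypropanoyl}oxazolidin-2-one | C=CCO[C@@H](C(=O)N1C(=O)OC[C@H]1Cc1ccccc1)[C@@H](O)c1c(Br)cc(OCc2ccccc2)cc1OCc1ccccc1
F6 | step 6 | (R)-4-benzyl-3-{(2R)-2-(allyloxy)-3-[2,4-bis(benzyloxy)-6-bromophenyl]propanoyl}oxazolidin-2-one | C=CCO[C@H](Cc1c(Br)cc(OCc2ccccc2)cc1OCc1ccccc1)C(=O)N1C(=O)OC[C@H]1Cc1ccccc1
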